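**Retrosynthetic overview**
1. Formamide 20 ⇐ amine 19 ⇐ tertiary azide 18 ⇐ exocyclic-methylene cis-decalin 17: the C10–N bond and the C10 stereocentre come last, by convex-face Markovnikov hydroazidation.
2. 17 ⇐ aldehyde 14: ring B is closed at C8–C9 by a type-two carbonyl-ene reaction onto the isopropenyl group, then C8 is deoxygenated.
3. 14 ⇐ ester 10: the C6–C7 bond and the C6/C7 stereocentres come from an Ireland–Claisen rearrangement that joins dienol 7 (ring A, C1, C9, C10; limonene series) to oxanylacetic acid 6.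
4. 6 ⇐ vinyl chloro-oxane 2 ⇐ (R)-linalool 1: the oxane ring and the C14–Cl centre come from the proposed catalyst-controlled 6-endo chloroetherification; C11 is the linalool carbinol carbon.
5. Ring order: oxane first (step 1), ring A bought intact in 7, ring B last (step 7).

In step 1 the cinchona dimer is taken from the ligand series that gives the (S)-C–Cl centre with (R)-linalool.

Locants used in the "Why" lines: decalin C1–C10 (C1 and C6 ring fusion, C4=C5 alkene, C7 bears the oxane, C10 bears nitrogen); oxane C11–C15 (C11 quaternary O–C(CH3), C14 CHCl, C15 C(CH3)2).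

**Route**

Step 1
Reactants: 1 (R)-linalool [(3R)-3,7-dimethylocta-1,6-dien-3-ol]
Product: 2 (3S,6R)-3-chloro-6-ethenyl-2,2,6-trimethyloxane
Conditions: N-chlorosuccinimide (1.2 equiv), hydroquinidine or hydroquinine 1,4-phthalazinediyl diether [(DHQD)2PHAL or (DHQ)2PHAL] (10 mol %; the quasi-enantiomer that furnishes the (3S,6R) product), PhCO2H (20 mol %), CHCl3/hexane 1:1, −30 °C
Reagents that add atoms: N-chlorosuccinimide, ClN1C(=O)CCC1=O
Why: Proposed new method: a catalyst-controlled 6-endo chloroetherification in which the dimeric cinchona alkaloid hydrogen-bonds the tertiary hydroxyl while its protonated quinuclidine/benzoic acid pair activates the N–Cl bond, so that chlorenium transfer to one π-face of the 2-methyl-2-alkene is concerted with anti attack of oxygen at the tertiary carbon (Markovnikov polarisation gives the six-membered ring, and nucleophile assistance outruns ene-type allylic chlorination), the catalyst rather than the unbiased substrate (vinyl and methyl at C11 are nearly isosteric) fixing C14 as S with equatorial chlorine; the closest known reaction type is the cinchona-dimer-catalysed enantioselective chlorolactonisation and chloroetherification of aryl-substituted or 1,1-disubstituted alkenes, not yet shown for a trialkyl alkene closed by a tertiary alcohol in the 6-endo mode.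

Step 2
Reactants: 2 (3S,6R)-3-chloro-6-ethenyl-2,2,6-trimethyloxane
Product: 4 2-[(2R,5S)-5-chloro-2,6,6-trimethyloxan-2-yl]ethan-1-ol, via trialkylborane 3 (not isolated)
Conditions: 9-borabicyclo[3.3.1]nonane, THF, 0 °C → rt; then NaOH, H2O2, 0 °C
Reagents that add atoms: 9-borabicyclo[3.3.1]nonane, B1C2CCCC1CCC2 (boron and ring carbons of 3); hydrogen peroxide, OO (hydroxyl oxygen of 4)
Why: Hydroboration–oxidation: the bulky borane adds anti-Markovnikov to the only remaining alkene (a vinyl group on a quaternary carbon) and oxidation of the C–B bond gives the primary alcohol without touching C11 or C14.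

Step 3
Reactants: 4 2-[(2R,5S)-5-chloro-2,6,6-trimethyloxan-2-yl]ethan-1-ol
Product: 6 2-[(2R,5S)-5-chloro-2,6,6-trimethyloxan-2-yl]acetic acid, via aldehyde 5 (not isolated)
Conditions: (2,2,6,6-tetramethylpiperidin-1-yl)oxyl (20 mol %), PhI(OAc)2 (2.2 equiv), MeCN/H2O 1:1, rt
Reagents that add atoms: water, O
Why: Nitroxyl-catalysed oxidation of the primary alcohol through aldehyde 5 to the acid under near-neutral conditions leaves the secondary chloride and the di-tertiary ether intact and affects no stereocentre.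

Step 4
Reactants: 6 2-[(2R,5S)-5-chloro-2,6,6-trimethyloxan-2-yl]acetic acid; 7 (1S,4R)-1-methyl-4-(prop-1-en-2-yl)cyclohex-2-en-1-ol
Product: 10 (1S,4R)-1-methyl-4-(prop-1-en-2-yl)cyclohex-2-en-1-yl 2-[(2R,5S)-5-chloro-2,6,6-trimethyloxan-2-yl]acetate, via acid chloride 8 (not isolated), via lithium alkoxide 9 (not isolated)
Conditions: 6, (COCl)2, N,N-dimethylformamide (cat.), CH2Cl2, 0 °C → rt; 7, n-BuLi, THF, −78 °C; then 8 added to 9, −78 → 0 °C
Reagents that add atoms: oxalyl chloride, ClC(=O)C(Cl)=O (chlorine of 8); n-butyllithium, [Li]CCCC (lithium of 9)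
Why: O-acylation of a lithium tertiary alkoxide by an acid chloride esterifies the hindered tertiary allylic alcohol without ionising it, so the C4–O configuration of 7 (oxygen cis to the isopropenyl group) is retained for the chirality relay.

Step 5
Reactants: 10 (1S,4R)-1-methyl-4-(prop-1-en-2-yl)cyclohex-2-en-1-yl 2-[(2R,5S)-5-chloro-2,6,6-trimethyloxan-2-yl]acetate
Product: 13 (2S)-2-[(2R,5S)-5-chloro-2,6,6-trimethyloxan-2-yl]-2-[(1S,6R)-3-methyl-6-(prop-1-en-2-yl)cyclohex-2-en-1-yl]ethan-1-ol, via silyl ketene acetal 11 (not isolated), via trimethylsilyl ester 12 (not isolated)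
Conditions: LiN(iPr)2, Me3SiCl, Et3N, THF, −78 °C, then rt, 4 h; then LiAlH4, 0 °C
Reagents that add atoms: chlorotrimethylsilane, C[Si](C)(C)Cl (silyl group of 11 and 12)
Why: Ireland–Claisen rearrangement: kinetic enolisation with in-situ silylation (faster than β-alkoxide loss) gives the (E)-silyl ketene acetal 11, which rearranges suprafacially on the face carrying the C4–O bond, so the new C6–C7 bond is cis to the isopropenyl group (C6 S by 1,3-chirality transfer) and the C4=C5 alkene is formed, while the chair transition state with the oxane pseudo-axial on C7 and pointing away from ring A sets C7; the silyl ester is reduced to the alcohol in the same flask.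

Step 6
Reactants: 13 (2S)-2-[(2R,5S)-5-chloro-2,6,6-trimethyloxan-2-yl]-2-[(1S,6R)-3-methyl-6-(prop-1-en-2-yl)cyclohex-2-en-1-yl]ethan-1-ol
Product: 14 (2R)-2-[(2R,5S)-5-chloro-2,6,6-trimethyloxan-2-yl]-2-[(1S,6R)-3-methyl-6-(prop-1-en-2-yl)cyclohex-2-en-1-yl]acetaldehyde
Conditions: Dess–Martin periodinane, pyridine, CH2Cl2, 0 °C → rt
Reagents that add atoms: none
Why: Dess–Martin oxidation of the hindered primary alcohol under buffered, non-epimerising conditions gives the α-branched aldehyde with C7 intact (the descriptor changes only because of substituent priorities).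

Step 7
Reactants: 14 (2R)-2-[(2R,5S)-5-chloro-2,6,6-trimethyloxan-2-yl]-2-[(1S,6R)-3-methyl-6-(prop-1-en-2-yl)cyclohex-2-en-1-yl]acetaldehyde
Product: 15 (1S,2R,4aR,8aS)-1-[(2R,5S)-5-chloro-2,6,6-trimethyloxan-2-yl]-7-methyl-4-methylidene-1,2,3,4,4a,5,6,8a-octahydronaphthalen-2-ol
Conditions: Me2AlCl (1.5 equiv), CH2Cl2, −78 → 0 °C
Reagents that add atoms: none
Why: Lewis-acid-promoted type-two intramolecular carbonyl-ene reaction: the terminal carbon C9 of the isopropenyl group adds to the activated aldehyde carbon C8 while an allylic methyl hydrogen passes to oxygen, closing ring B as the cis-fused decalin (both ring-fusion centres already set) with an exocyclic C10 methylene; the C8 carbinol (axial 2R epimer expected from the chair ene transition state) is removed in step 9, so its configuration is inconsequential.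

Step 8
Reactants: 15 (1S,2R,4aR,8aS)-1-[(2R,5S)-5-chloro-2,6,6-trimethyloxan-2-yl]-7-methyl-4-methylidene-1,2,3,4,4a,5,6,8a-octahydronaphthalen-2-ol
Product: 16 O-[(1S,2R,4aR,8aS)-1-[(2R,5S)-5-chloro-2,6,6-trimethyloxan-2-yl]-7-methyl-4-methylidene-1,2,3,4,4a,5,6,8a-octahydronaphthalen-2-yl] 1H-imidazole-1-carbothioate
Conditions: 1,1'-thiocarbonyldiimidazole, 4-(dimethylamino)pyridine (cat.), ClCH2CH2Cl, 70 °C
Reagents that add atoms: 1,1'-thiocarbonyldiimidazole, S=C(n1ccnc1)n1ccnc1
Why: Neutral thioacylation of the secondary alcohol (first half of a Barton–McCombie deoxygenation) tolerates both alkenes and the chloride and changes no stereocentre.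

Step 9
Reactants: 16 O-[(1S,2R,4aR,8aS)-1-[(2R,5S)-5-chloro-2,6,6-trimethyloxan-2-yl]-7-methyl-4-methylidene-1,2,3,4,4a,5,6,8a-octahydronaphthalen-2-yl] 1H-imidazole-1-carbothioate
Product: 17 (2R,5S)-5-chloro-2,6,6-trimethyl-2-[(1R,4aR,8aS)-7-methyl-4-methylidene-1,2,3,4,4a,5,6,8a-octahydronaphthalen-1-yl]oxane
Conditions: Bu3SnH, 2,2'-azobis(2-methylpropionitrile) (cat.), toluene, 90 °C
Reagents that add atoms: none
Why: Barton–McCombie radical deoxygenation: the stannyl radical adds to C=S, the C8–O bond fragments, and the secondary C8 radical is quenched by Bu3SnH faster than homoallyl rearrangement or attack on the neopentyl-type secondary chloride, leaving C8 as CH2.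

Step 10
Reactants: 17 (2R,5S)-5-chloro-2,6,6-trimethyl-2-[(1R,4aR,8aS)-7-methyl-4-methylidene-1,2,3,4,4a,5,6,8a-octahydronaphthalen-1-yl]oxane
Product: 18 (2R,5S)-2-[(1R,4R,4aR,8aS)-4-azido-4,7-dimethyl-1,2,3,4,4a,5,6,8a-octahydronaphthalen-1-yl]-5-chloro-2,6,6-trimethyloxane
Conditions: Fe2(C2O4)3·6H2O, NaN3, NaBH4, EtOH/H2O/THF, 0 °C
Reagents that add atoms: sodium azide, [Na+].[N-]=[N+]=[N-]
Why: Markovnikov radical hydroazidation by metal-hydride hydrogen-atom transfer: hydrogen adds to the exposed exocyclic CH2 (faster than to the trisubstituted C4=C5 alkene) and the tertiary C10 radical takes azide from iron on the convex α-face (equatorial attack, because the axial C6–C5 bond of ring A blocks the β-axial trajectory), setting C10 as R with equatorial nitrogen and axial methyl.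

Step 11
Reactants: 18 (2R,5S)-2-[(1R,4R,4aR,8aS)-4-azido-4,7-dimethyl-1,2,3,4,4a,5,6,8a-octahydronaphthalen-1-yl]-5-chloro-2,6,6-trimethyloxane
Product: 19 (1R,4R,4aS,8aR)-4-[(2R,5S)-5-chloro-2,6,6-trimethyloxan-2-yl]-1,6-dimethyl-1,2,3,4,4a,7,8,8a-octahydronaphthalen-1-amine
Conditions: LiAlH4, Et2O, 0 °C → rt
Reagents that add atoms: none
Why: Hydride reduction of the tertiary azide to the primary amine with loss of N2 leaves C10 untouched, and the hindered secondary chloride next to a quaternary carbon is inert to LiAlH4 at this temperature.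

Step 12
Reactants: 19 (1R,4R,4aS,8aR)-4-[(2R,5S)-5-chloro-2,6,6-trimethyloxan-2-yl]-1,6-dimethyl-1,2,3,4,4a,7,8,8a-octahydronaphthalen-1-amine
Product: 20 N-[(1R,4R,4aS,8aR)-4-[(2R,5S)-5-chloro-2,6,6-trimethyloxan-2-yl]-1,6-dimethyl-1,2,3,4,4a,7,8,8a-octahydronaphthalen-1-yl]formamide
Conditions: acetic formic anhydride, CH2Cl2, 0 °C → rt
Reagents that add atoms: acetic formic anhydride, CC(=O)OC=O
Why: N-formylation of the hindered α-tertiary amine by the mixed anhydride, whose formyl carbonyl is far more electrophilic than the acetyl one, gives the target without touching any stereocentre.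

**Compound list**

1 | (R)-linalool, (3R)-3,7-dimethylocta-1,6-dien-3-ol | C=C[C@](C)(O)CCC=C(C)C | starting material
2 | (3S,6R)-3-chloro-6-ethenyl-2,2,6-trimethyloxane | C=C[C@@]1(C)CC[C@H](Cl)C(C)(C)O1 | intermediate
3 | 9-{2-[(2S,5S)-5-chloro-2,6,6-trimethyloxan-2-yl]ethyl}-9-borabicyclo[3.3.1]nonane | B1(C2CCCC1CCC2)CC[C@@]1(C)CC[C@H](Cl)C(C)(C)O1 | intermediate
4 | 2-[(2R,5S)-5-chloro-2,6,6-trimethyloxan-2-yl]ethan-1-ol | OCC[C@@]1(C)CC[C@H](Cl)C(C)(C)O1 | intermediate
5 | 2-[(2R,5S)-5-chloro-2,6,6-trimethyloxan-2-yl]acetaldehyde | O=CC[C@@]1(C)CC[C@H](Cl)C(C)(C)O1 | intermediate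
6 | 2-[(2R,5S)-5-chloro-2,6,6-trimethyloxan-2-yl]acetic acid | OC(=O)C[C@@]1(C)CC[C@H](Cl)C(C)(C)O1 | intermediate
7 | (1S,4R)-1-methyl-4-(prop-1-en-2-yl)cyclohex-2-en-1-ol (hydroxyl and isopropenyl on the same face) | C[C@@]1(O)C=C[C@H](C(C)=C)CC1 | starting material
8 | 2-[(2R,5S)-5-chloro-2,6,6-trimethyloxan-2-yl]acetyl chloride | ClC(=O)C[C@@]1(C)CC[C@H](Cl)C(C)(C)O1 | intermediate
9 | lithium (1S,4R)-1-methyl-4-(prop-1-en-2-yl)cyclohex-2-en-1-olate | C[C@@]1(O[Li])C=C[C@H](C(C)=C)CC1 | intermediate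
10 | (1S,4R)-1-methyl-4-(prop-1-en-2-yl)cyclohex-2-en-1-yl 2-[(2R,5S)-5-chloro-2,6,6-trimethyloxan-2-yl]acetate | C[C@@]1(OC(=O)C[C@@]2(C)CC[C@H](Cl)C(C)(C)O2)C=C[C@H](C(C)=C)CC1 | intermediate
11 | (2R,5S)-5-chloro-2,6,6-trimethyl-2-[(E)-2-{[(1S,4R)-1-methyl-4-(prop-1-en-2-yl)cyclohex-2-en-1-yl]oxy}-2-[(trimethylsilyl)oxy]ethenyl]oxane | C[C@@]1(O/C(O[Si](C)(C)C)=C\[C@@]2(C)CC[C@H](Cl)C(C)(C)O2)C=C[C@H](C(C)=C)CC1 | intermediate
12 | trimethylsilyl (2R)-2-[(2R,5S)-5-chloro-2,6,6-trimethyloxan-2-yl]-2-[(1S,6R)-3-methyl-6-(prop-1-en-2-yl)cyclohex-2-en-1-yl]acetate | CC1=C[C@H]([C@@H](C(=O)O[Si](C)(C)C)[C@@]2(C)CC[C@H](Cl)C(C)(C)O2)[C@@H](CC1)C(C)=C | intermediate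
13 | (2S)-2-[(2R,5S)-5-chloro-2,6,6-trimethyloxan-2-yl]-2-[(1S,6R)-3-methyl-6-(prop-1-en-2-yl)cyclohex-2-en-1-yl]ethan-1-ol | CC1=C[C@H]([C@@H](CO)[C@@]2(C)CC[C@H](Cl)C(C)(C)O2)[C@@H](CC1)C(C)=C | intermediate
14 | (2R)-2-[(2R,5S)-5-chloro-2,6,6-trimethyloxan-2-yl]-2-[(1S,6R)-3-methyl-6-(prop-1-en-2-yl)cyclohex-2-en-1-yl]acetaldehyde | CC1=C[C@H]([C@@H](C=O)[C@@]2(C)CC[C@H](Cl)C(C)(C)O2)[C@@H](CC1)C(C)=C | intermediate
15 | (1S,2R,4aR,8aS)-1-[(2R,5S)-5-chloro-2,6,6-trimethyloxan-2-yl]-7-methyl-4-methylidene-1,2,3,4,4a,5,6,8a-octahydronaphthalen-2-ol | CC1=C[C@H]2[C@@H](CC1)C(=C)C[C@@H](O)[C@H]2[C@@]1(C)CC[C@H](Cl)C(C)(C)O1 | intermediate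
16 | O-[(1S,2R,4aR,8aS)-1-[(2R,5S)-5-chloro-2,6,6-trimethyloxan-2-yl]-7-methyl-4-methylidene-1,2,3,4,4a,5,6,8a-octahydronaphthalen-2-yl] 1H-imidazole-1-carbothioate | CC1=C[C@H]2[C@@H](CC1)C(=C)C[C@@H](OC(=S)n3ccnc3)[C@H]2[C@@]1(C)CC[C@H](Cl)C(C)(C)O1 | intermediate
17 | (2R,5S)-5-chloro-2,6,6-trimethyl-2-[(1R,4aR,8aS)-7-methyl-4-methylidene-1,2,3,4,4a,5,6,8a-octahydronaphthalen-1-yl]oxane | CC1=C[C@H]2[C@@H](CC1)C(=C)CC[C@H]2[C@@]1(C)CC[C@H](Cl)C(C)(C)O1 | intermediate
18 | (2R,5S)-2-[(1R,4R,4aR,8aS)-4-azido-4,7-dimethyl-1,2,3,4,4a,5,6,8a-octahydronaphthalen-1-yl]-5-chloro-2,6,6-trimethyloxane | CC1=C[C@H]2[C@@H](CC1)[C@](C)(N=[N+]=[N-])CC[C@H]2[C@@]1(C)CC[C@H](Cl)C(C)(C)O1 | intermediate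
19 | (1R,4R,4aS,8aR)-4-[(2R,5S)-5-chloro-2,6,6-trimethyloxan-2-yl]-1,6-dimethyl-1,2,3,4,4a,7,8,8a-octahydronaphthalen-1-amine | CC1=C[C@H]2[C@@H](CC1)[C@](C)(N)CC[C@H]2[C@@]1(C)CC[C@H](Cl)C(C)(C)O1 | intermediate
20 | N-[(1R,4R,4aS,8aR)-4-[(2R,5S)-5-chloro-2,6,6-trimethyloxan-2-yl]-1,6-dimethyl-1,2,3,4,4a,7,8,8a-octahydronaphthalen-1-yl]formamide | CC1=C[C@H]2[C@@H](CC1)[C@](C)(NC=O)CC[C@H]2[C@@]1(C)CC[C@H](Cl)C(C)(C)O1 | target

**Step count and risks**

Total step count: 12. Longest linear sequence: 12 steps (1 → 20; dienol 7 is purchased and enters at step 4).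

The three steps most likely to fail are steps 1, 5 and 10.

Step 1 is the proposed new method. It may give ene-type allylic chlorination, some five-membered ether, or too little catalyst control at C14, since the substrate itself has almost no bias. The fallback uses known chemistry, sets out from 1 and returns at 2. Shi epoxidation of the trisubstituted alkene of 1 (1,2:4,5-di-O-isopropylidene-β-D-erythro-2,3-hexodiulo-2,6-pyranose as catalyst, KHSO5, K2CO3, MeCN/dimethoxymethane/aqueous buffer, 0 °C) gives the epoxide (3R)-5-[(2R)-3,3-dimethyloxiran-2-yl]-3-methylpent-1-en-3-ol F1. Catalytic 10-camphorsulfonic acid in CH2Cl2 then opens the epoxide at its tertiary carbon with the tertiary hydroxyl, giving the pyranoid alcohol (3R,6R)-6-ethenyl-2,2,6-trimethyloxan-3-ol F2, which is separated from the furanoid isomer by chromatography. Appel chlorination of F2 (PPh3, CCl4, reflux) proceeds with inversion at the carbinol carbon and gives 2.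

Step 5 carries two risks: β-alkoxide loss from the ester enolate, and leakage between chair and boat transition states that would erode C7. The fallback replaces the enolate Claisen by a neutral amide-acetal (Eschenmoser) Claisen; it sets out from 6 (with 7) and returns at 13. Acid 6 is converted through acid chloride 8 with Me2NH into 2-[(2R,5S)-5-chloro-2,6,6-trimethyloxan-2-yl]-N,N-dimethylacetamide F3. O-Methylation with Me3OBF4 in CH2Cl2 gives [2-[(2R,5S)-5-chloro-2,6,6-trimethyloxan-2-yl]-1-methoxyethylidene]dimethylazanium tetrafluoroborate F4, and NaOMe in MeOH gives the amide acetal 2-[(2R,5S)-5-chloro-2,6,6-trimethyloxan-2-yl]-1,1-dimethoxy-N,N-dimethylethan-1-amine F5. Heating F5 with 7 in xylene at 140 °C with removal of methanol forms the ketene N,O-acetal with the oxane cis to the allylic oxygen, which rearranges through the chair to (2R)-2-[(2R,5S)-5-chloro-2,6,6-trimethyloxan-2-yl]-N,N-dimethyl-2-[(1S,6R)-3-methyl-6-(prop-1-en-2-yl)cyclohex-2-en-1-yl]acetamide F6. LiBHEt3 in THF reduces F6 to alcohol 13.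

Step 10 may suffer from competing hydrogen-atom transfer to the C4=C5 alkene or from incomplete facial control at C10. The fallback is an ionic Markovnikov route; it sets out from 17 and returns at 18. Azidomercuration with Hg(OAc)2 and NaN3 in THF/H2O at 50 °C is much faster on 1,1-disubstituted than on trisubstituted alkenes. Azide opens the mercurinium ion at the tertiary carbon from the open α-face, giving {[(1R,4R,4aS,8aR)-1-azido-4-[(2R,5S)-5-chloro-2,6,6-trimethyloxan-2-yl]-6-methyl-1,2,3,4,4a,7,8,8a-octahydronaphthalen-1-yl]methyl}mercury acetate F7. Reductive demercuration with NaBH4 in aqueous NaOH gives azide 18.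

**Further compounds**

F1 | step 1 | (3R)-5-[(2R)-3,3-dimethyloxiran-2-yl]-3-methylpent-1-en-3-ol | C=C[C@](C)(O)CC[C@H]1OC1(C)C
F2 | step 1 | (3R,6R)-6-ethenyl-2,2,6-trimethyloxan-3-ol | C=C[C@@]1(C)CC[C@@H](O)C(C)(C)O1
F3 | step 5 | 2-[(2R,5S)-5-chloro-2,6,6-trimethyloxan-2-yl]-N,N-dimethylacetamide | CN(C)C(=O)C[C@@]1(C)CC[C@H](Cl)C(C)(C)O1
F4 | step 5 | [2-[(2R,5S)-5-chloro-2,6,6-trimethyloxan-2-yl]-1-methoxyethylidene]dimethylazanium tetrafluoroborate | COC(C[C@@]1(C)CC[C@H](Cl)C(C)(C)O1)=[N+](C)C.F[B-](F)(F)F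
F5 | step 5 | 2-[(2R,5S)-5-chloro-2,6,6-trimethyloxan-2-yl]-1,1-dimethoxy-N,N-dimethylethan-1-amine | COC(OC)(C[C@@]1(C)CC[C@H](Cl)C(C)(C)O1)N(C)C
F6 | step 5 | (2R)-2-[(2R,5S)-5-chloro-2,6,6-trimethyloxan-2-yl]-N,N-dimethyl-2-[(1S,6R)-3-methyl-6-(prop-1-en-2-yl)cyclohex-2-en-1-yl]acetamide | CC1=C[C@H]([C@@H](C(=O)N(C)C)[C@@]2(C)CC[C@H](Cl)C(C)(C)O2)[C@@H](CC1)C(C)=C
F7 | step 10 | {[(1R,4R,4aS,8aR)-1-azido-4-[(2R,5S)-5-chloro-2,6,6-trimethyloxan-2-yl]-6-methyl-1,2,3,4,4a,7,8,8a-octahydronaphthalen-1-yl]methyl}mercury acetate | CC1=C[C@H]2[C@@H](CC1)[C@](C[Hg]OC(C)=O)(N=[N+]=[N-])CC[C@H]2[C@@]1(C)CC[C@H](Cl)C(C)(C)O1
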